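**Retrosynthetic overview**

1. Locants are those of the target decalin: C1 carries the propanoic acid chain, C2 the isopropylidene, C4a the ring-fusion H, C5 methyl and aryl-methyl, C6 methyl, C8a the angular methyl; ring A = C1–C4, C4a, C8a and ring B = C4a–C8a.
2. Late stage: acid ⇐ silyl-protected primary alcohol; phenol ⇐ MOM ether; C2=CMe2 ⇐ C2 ketone through its enol triflate, an isopropenyl Suzuki coupling and 1,4-hydrogenation of the diene.
3. cis Ring fusion (H-4a) ⇐ hydroxyl-directed hydrogenation of the C4=C4a alkene; the directing axial C2 alcohol is set by a ketoreductase on the bicyclic enedione; C6 methyl ⇐ methylenation and hydrogenation of the C6 ketone.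
4. C5 quaternary centre ⇐ deconjugative benzylation of the extended enolate of the ring-B enone with an aryl-methyl bromide made from 4-methoxy-2-methylphenol.
5. Ring order: ring A comes from benzoquinone monoketal (first stereocentre, C1, by copper-catalysed asymmetric conjugate addition of a dialkylzinc); ring B is then built on it by Michael addition to ethyl vinyl ketone and aldol condensation.

Abbreviations in names: TBDPSO = tert-butyl(diphenyl)silyloxy; TESO = triethylsilyloxy; MOM = methoxymethyl; ArCH2 = [5-methoxy-2-(methoxymethoxy)-3-methylphenyl]methyl.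

Assumption: the (R,S,S) phosphoramidite, O,O′-[(R)-1,1′-binaphthyl-2,2′-diyl] N,N-bis[(S)-1-phenylethyl]phosphoramidite, is taken to give the 5S adduct in step 6 (sense of induction carried over from cyclohex-2-enone); the mirror-image ligand would be used if it proved otherwise.

**Route**

Step 1
Reactants: 1 4-methoxy-2-methylphenol
Product: 2 2-hydroxy-5-methoxy-3-methylbenzaldehyde
Conditions: MgCl2, Et3N, (CH2O)n, MeCN, reflux; aq HCl
Reagents that add atoms: paraformaldehyde (formaldehyde), C=O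
Why: Magnesium-phenoxide-directed ortho-formylation (Casnati–Skattebøl) can reach only the single free ortho position, a second formaldehyde serving as hydride acceptor.

Step 2
Reactants: 2 2-hydroxy-5-methoxy-3-methylbenzaldehyde
Product: 3 5-methoxy-2-(methoxymethoxy)-3-methylbenzaldehyde
Conditions: MOMCl, i-Pr2NEt, CH2Cl2, 0 °C to reflux
Reagents that add atoms: chloromethyl methyl ether, COCCl
Why: O-Alkylation of the phenol gives a MOM acetal that survives the strong bases, ylides, hydrides and fluoride used later.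

Step 3
Reactants: 3 5-methoxy-2-(methoxymethoxy)-3-methylbenzaldehyde
Product: 4 [5-methoxy-2-(methoxymethoxy)-3-methylphenyl]methanol
Conditions: NaBH4, MeOH, 0 °C
Reagents that add atoms: none
Why: Simple hydride reduction of the aldehyde to the benzylic alcohol.

Step 4
Reactants: 4 [5-methoxy-2-(methoxymethoxy)-3-methylphenyl]methanol
Product: 5 1-(bromomethyl)-5-methoxy-2-(methoxymethoxy)-3-methylbenzene
Conditions: CBr4, PPh3, CH2Cl2, 0 °C
Reagents that add atoms: tetrabromomethane, BrC(Br)(Br)Br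
Why: Appel bromination converts the benzylic alcohol to the bromide under neutral conditions that leave the MOM acetal intact.

Step 5
Reactants: 6 3-iodopropan-1-ol
Product: 7 tert-butyl(3-iodopropoxy)diphenylsilane
Conditions: t-BuPh2SiCl, imidazole, CH2Cl2, rt
Reagents that add atoms: tert-butyl(chloro)diphenylsilane, CC(C)(C)[Si](Cl)(c1ccccc1)c1ccccc1
Why: Silylation of the primary alcohol gives a robust ether that carries the future carboxyl carbon through the route.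

Step 6
Reactants: 7 tert-butyl(3-iodopropoxy)diphenylsilane; 8 4,4-dimethoxycyclohexa-2,5-dien-1-one
Product: 10 (5S)-5-[3-(TBDPSO)propyl]-4,4-dimethoxycyclohex-2-en-1-one, via dialkylzinc 9 (not isolated)
Conditions: Et2Zn (neat), 50 °C, then vacuum; Cu(OTf)2 (2 mol %), (R,S,S)-phosphoramidite (4 mol %), PhMe, −30 °C; aq NH4Cl
Reagents that add atoms: none
Why: Iodine–zinc exchange gives the functionalised dialkylzinc, and copper/phosphoramidite-catalysed asymmetric conjugate addition desymmetrises the prochiral dienone, the chiral catalyst choosing one enantiotopic face of either enone to set the first stereocentre (5S).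

Step 7
Reactants: 10 (5S)-5-[3-(TBDPSO)propyl]-4,4-dimethoxycyclohex-2-en-1-one
Product: 12 (5S,6S)-5-[3-(TBDPSO)propyl]-4,4-dimethoxy-6-methylcyclohex-2-en-1-one, via lithium enolate 11 (not isolated)
Conditions: LiN(i-Pr)2, THF, −78 °C; MeI, −78 to 0 °C
Reagents that add atoms: iodomethane, CI
Why: Kinetic α′-enolate alkylation can occur only at C6 because the other α position is part of the enone; methyl enters trans to the neighbouring chain, and this centre is re-planarised in the next step.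

Step 8
Reactants: 12 (5S,6S)-5-[3-(TBDPSO)propyl]-4,4-dimethoxy-6-methylcyclohex-2-en-1-one; 13 pent-1-en-3-one
Product: 14 (5S,6S)-5-[3-(TBDPSO)propyl]-4,4-dimethoxy-6-methyl-6-(3-oxopentyl)cyclohex-2-en-1-one
Conditions: KOt-Bu (0.15 equiv), t-BuOH/THF, 0 °C
Reagents that add atoms: none
Why: Base-catalysed Michael addition of the only possible (cross-conjugated α′) enolate; the acceptor attacks the methyl-bearing enolate carbon anti to the pseudoaxial C5 side chain (allylic 1,2-strain control), so the new quaternary centre has methyl cis to the chain.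

Step 9
Reactants: 14 (5S,6S)-5-[3-(TBDPSO)propyl]-4,4-dimethoxy-6-methyl-6-(3-oxopentyl)cyclohex-2-en-1-one
Product: 15 (2S,3S)-3-[3-(TBDPSO)propyl]-4,4-dimethoxy-2-methyl-2-(3-oxopentyl)cyclohexan-1-one
Conditions: H2 (1 atm), Pd/C, EtOAc, trace Et3N, rt
Reagents that add atoms: none
Why: Heterogeneous hydrogenation removes the conjugated disubstituted C=C that served as a regiochemical blocking group; ketones, acetal and stereocentres are untouched.

Step 10
Reactants: 15 (2S,3S)-3-[3-(TBDPSO)propyl]-4,4-dimethoxy-2-methyl-2-(3-oxopentyl)cyclohexan-1-one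
Product: 16 (4aS,5S)-5-[3-(TBDPSO)propyl]-6,6-dimethoxy-1,4a-dimethyl-4,4a,5,6,7,8-hexahydronaphthalen-2(3H)-one
Conditions: NaOMe, MeOH, 55 °C
Reagents that add atoms: none
Why: Intramolecular aldol condensation (second half of a Robinson annulation) closes ring B by attack of the ethyl-ketone α-carbon on the ring ketone and dehydration to the tetrasubstituted enone; no stereocentre is affected.

Step 11
Reactants: 16 (4aS,5S)-5-[3-(TBDPSO)propyl]-6,6-dimethoxy-1,4a-dimethyl-4,4a,5,6,7,8-hexahydronaphthalen-2(3H)-one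
Product: 17 (4aS,5S)-5-[3-(TBDPSO)propyl]-1,4a-dimethyl-4,4a,7,8-tetrahydronaphthalene-2,6(3H,5H)-dione
Conditions: pyridinium p-toluenesulfonate (cat.), acetone/H2O, rt
Reagents that add atoms: water, O
Why: Mild acetal hydrolysis frees the ring-A ketone only now that the adjacent quaternary carbon rules out aromatisation; the side chain sits equatorial, so C5 is also the thermodynamic epimer.

Step 12
Reactants: 17 (4aS,5S)-5-[3-(TBDPSO)propyl]-1,4a-dimethyl-4,4a,7,8-tetrahydronaphthalene-2,6(3H,5H)-dione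
Product: 18 (4aS,5S,6R)-5-[3-(TBDPSO)propyl]-6-hydroxy-1,4a-dimethyl-4,4a,5,6,7,8-hexahydronaphthalen-2(3H)-one
Conditions: ketoreductase (R-selective, from a screening panel), NADP+ (cat.), i-PrOH, pH 7 phosphate buffer/DMSO, 30 °C
Reagents that add atoms: none
Why: Biocatalytic carbonyl reduction: the ketoreductase reduces only the saturated ring ketone (the hindered tetrasubstituted enone is not accepted) and, under catalyst control, gives the axial 6R alcohol cis to the side chain, the hydroxyl that later directs the ring-fusion hydrogenation.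

Step 13
Reactants: 18 (4aS,5S,6R)-5-[3-(TBDPSO)propyl]-6-hydroxy-1,4a-dimethyl-4,4a,5,6,7,8-hexahydronaphthalen-2(3H)-one
Product: 19 (4aS,5S,6R)-5-[3-(TBDPSO)propyl]-1,4a-dimethyl-6-(TESO)-4,4a,5,6,7,8-hexahydronaphthalen-2(3H)-one
Conditions: Et3SiCl, imidazole, DMF, rt
Reagents that add atoms: chlorotriethylsilane, CC[Si](Cl)(CC)CC
Why: Silyl protection prevents O-benzylation in the next step; the triethylsilyl ether can later be removed in the presence of the primary TBDPS ether.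

Step 14
Reactants: 19 (4aS,5S,6R)-5-[3-(TBDPSO)propyl]-1,4a-dimethyl-6-(TESO)-4,4a,5,6,7,8-hexahydronaphthalen-2(3H)-one; 5 1-(bromomethyl)-5-methoxy-2-(methoxymethoxy)-3-methylbenzene
Product: 21 (1R,4aS,5S,6R)-1-(ArCH2)-5-[3-(TBDPSO)propyl]-1,4a-dimethyl-6-(TESO)-3,4,4a,5,6,7-hexahydronaphthalen-2(1H)-one, via potassium dienolate 20 (not isolated)
Conditions: KOt-Bu, t-BuOH/THF, 0 °C; then 5
Reagents that add atoms: none
Why: Deconjugative α-alkylation of the thermodynamic extended enolate: the benzylic bromide attacks the α-carbon from the face opposite the axial angular methyl, creating the quaternary centre (benzyl trans, methyl cis to the angular methyl) and moving the alkene to the β,γ position.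

Step 15
Reactants: 21 (1R,4aS,5S,6R)-1-(ArCH2)-5-[3-(TBDPSO)propyl]-1,4a-dimethyl-6-(TESO)-3,4,4a,5,6,7-hexahydronaphthalen-2(1H)-one
Product: 22 tert-butyl{3-[(1S,2R,5S,8aS)-5-(ArCH2)-5,8a-dimethyl-6-methylidene-2-(TESO)-1,2,3,5,6,7,8,8a-octahydronaphthalen-1-yl]propoxy}diphenylsilane
Conditions: Ph3PCH3Br, KOt-Bu, PhMe, 90 °C
Reagents that add atoms: methyltriphenylphosphonium bromide, C[P+](c1ccccc1)(c1ccccc1)c1ccccc1.[Br-]
Why: Wittig methylenation with the small non-stabilised ylide at elevated temperature works on this neopentyl ketone, and the β,γ-alkene cannot move into conjugation because the α-carbon is quaternary.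

Step 16
Reactants: 22 tert-butyl{3-[(1S,2R,5S,8aS)-5-(ArCH2)-5,8a-dimethyl-6-methylidene-2-(TESO)-1,2,3,5,6,7,8,8a-octahydronaphthalen-1-yl]propoxy}diphenylsilane
Product: 23 tert-butyl{3-[(1S,2R,5S,6R,8aS)-5-(ArCH2)-5,6,8a-trimethyl-2-(TESO)-1,2,3,5,6,7,8,8a-octahydronaphthalen-1-yl]propoxy}diphenylsilane
Conditions: H2 (1 atm), RhCl(PPh3)3 (cat.), benzene/EtOH, rt
Reagents that add atoms: none
Why: Homogeneous hydrogenation reduces only the 1,1-disubstituted exocyclic alkene (the trisubstituted C4=C4a alkene lies between two quaternary carbons), and H2 adds anti to the axial C5 methyl, giving the equatorial C6 methyl cis to the C5 methyl.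

Step 17
Reactants: 23 tert-butyl{3-[(1S,2R,5S,6R,8aS)-5-(ArCH2)-5,6,8a-trimethyl-2-(TESO)-1,2,3,5,6,7,8,8a-octahydronaphthalen-1-yl]propoxy}diphenylsilane
Product: 24 (1S,2R,5S,6R,8aS)-5-(ArCH2)-1-[3-(TBDPSO)propyl]-5,6,8a-trimethyl-1,2,3,5,6,7,8,8a-octahydronaphthalen-2-ol
Conditions: HF·pyridine, pyridine, THF, 0 °C to rt
Reagents that add atoms: none
Why: Buffered fluoride desilylation cleaves the secondary triethylsilyl ether much faster than the primary TBDPS ether and leaves the aryl MOM acetal alone.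

Step 18
Reactants: 24 (1S,2R,5S,6R,8aS)-5-(ArCH2)-1-[3-(TBDPSO)propyl]-5,6,8a-trimethyl-1,2,3,5,6,7,8,8a-octahydronaphthalen-2-ol
Product: 25 (1S,2R,4aS,5S,6R,8aR)-5-(ArCH2)-1-[3-(TBDPSO)propyl]-5,6,8a-trimethyldecahydronaphthalen-2-ol
Conditions: H2 (1 atm), [Ir(cod)(PCy3)(py)]PF6 (10 mol %), CH2Cl2, rt
Reagents that add atoms: none
Why: Hydroxyl-directed homogeneous hydrogenation: the axial homoallylic C2 alcohol binds iridium and delivers H2 to its own face of the C4=C4a alkene, so H-4a ends cis to the C8a and C5 methyls (cis ring fusion) against the intrinsic steric bias.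

Step 19
Reactants: 25 (1S,2R,4aS,5S,6R,8aR)-5-(ArCH2)-1-[3-(TBDPSO)propyl]-5,6,8a-trimethyldecahydronaphthalen-2-ol
Product: 26 (1S,4aS,5S,6R,8aR)-5-(ArCH2)-1-[3-(TBDPSO)propyl]-5,6,8a-trimethyloctahydronaphthalen-2(1H)-one
Conditions: Dess–Martin periodinane, NaHCO3, CH2Cl2, rt
Reagents that add atoms: none
Why: Buffered hypervalent-iodine oxidation gives the ketone without base, so the adjacent side-chain-bearing C1 stereocentre is not epimerised.

Step 20
Reactants: 26 (1S,4aS,5S,6R,8aR)-5-(ArCH2)-1-[3-(TBDPSO)propyl]-5,6,8a-trimethyloctahydronaphthalen-2(1H)-one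
Product: 28 (1S,4aS,5S,6R,8aR)-5-(ArCH2)-1-[3-(TBDPSO)propyl]-5,6,8a-trimethyl-1,4,4a,5,6,7,8,8a-octahydronaphthalen-2-yl trifluoromethanesulfonate, via potassium enolate 27 (not isolated)
Conditions: KN(SiMe3)2, THF, −78 °C; PhNTf2
Reagents that add atoms: N-phenylbis(trifluoromethanesulfonimide), O=S(=O)(N(c1ccccc1)S(=O)(=O)C(F)(F)F)C(F)(F)F
Why: Kinetic enolisation occurs at the unhindered C3 methylene, not at the substituted C1, and O-triflation gives the C2=C3 enol triflate regioselectively with C1 untouched.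

Step 21
Reactants: 28 the enol triflate; 29 4,4,5,5-tetramethyl-2-(prop-1-en-2-yl)-1,3,2-dioxaborolane
Product: 30 tert-butyl{3-[(1S,4aS,5S,6R,8aR)-5-(ArCH2)-5,6,8a-trimethyl-2-(prop-1-en-2-yl)-1,4,4a,5,6,7,8,8a-octahydronaphthalen-1-yl]propoxy}diphenylsilane
Conditions: Pd(dppf)Cl2 (5 mol %), K3PO4, dioxane/H2O, 60 °C
Reagents that add atoms: none
Why: Suzuki–Miyaura coupling of the enol triflate with the isopropenyl boronate builds the 2-substituted 1,3-diene under mild base.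

Step 22
Reactants: 30 the 2-isopropenyl diene
Product: 31 tert-butyl{3-[(1S,4aS,5S,6R,8aR)-5-(ArCH2)-5,6,8a-trimethyl-2-(propan-2-ylidene)decahydronaphthalen-1-yl]propoxy}diphenylsilane
Conditions: H2 (50 atm), Cr(CO)3(η6-C10H8) (naphthalene complex, 20 mol %), THF, 45 °C
Reagents that add atoms: none
Why: Arene–chromium-tricarbonyl-catalysed 1,4-hydrogenation adds one H to each terminus of the s-cis diene and leaves the double bond between the inner carbons, giving the tetrasubstituted exocyclic isopropylidene regiospecifically without touching isolated alkenes or the arene.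

Step 23
Reactants: 31 the isopropylidene silyl ether
Product: 32 3-[(1S,4aS,5S,6R,8aR)-5-(ArCH2)-5,6,8a-trimethyl-2-(propan-2-ylidene)decahydronaphthalen-1-yl]propan-1-ol
Conditions: Bu4NF, THF, rt
Reagents that add atoms: none
Why: Fluoride cleaves the TBDPS ether (strong Si–F bond) while the MOM acetal and the alkene are inert.

Step 24
Reactants: 32 the primary alcohol
Product: 34 3-[(1S,4aS,5S,6R,8aR)-5-(ArCH2)-5,6,8a-trimethyl-2-(propan-2-ylidene)decahydronaphthalen-1-yl]propanoic acid, via aldehyde 33 (not isolated)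
Conditions: TEMPO (20 mol %), PhI(OAc)2 (2.5 equiv), MeCN/H2O, rt
Reagents that add atoms: water, O
Why: Oxoammonium-catalysed oxidation takes the primary alcohol through the aldehyde hydrate to the acid; with the phenol still masked as its MOM ether the electron-rich ring is not oxidised.

Step 25
Reactants: 34 the MOM-protected acid
Product: 36 3-[(1S,4aS,5S,6R,8aR)-5-[(2-hydroxy-5-methoxy-3-methylphenyl)methyl]-5,6,8a-trimethyl-2-(propan-2-ylidene)decahydronaphthalen-1-yl]propanoic acid, via bis(trimethylsilyl) derivative 35 (not isolated)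
Conditions: Me3SiOTf, 2,2′-bipyridyl, CH2Cl2, 0 °C; then H2O
Reagents that add atoms: none
Why: Silyl-triflate/bipyridyl cleavage of the aryl MOM acetal under buffered, non-protic conditions, then hydrolysis of the silyl ether and silyl ester, avoids protic acid that could isomerise the tetrasubstituted alkene or lactonise the acid onto it.

**Compound list**

1 | 4-methoxy-2-methylphenol | COc1ccc(O)c(C)c1 | starting material
2 | 2-hydroxy-5-methoxy-3-methylbenzaldehyde | COc1cc(C)c(O)c(C=O)c1 | intermediate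
3 | 5-methoxy-2-(methoxymethoxy)-3-methylbenzaldehyde | COc1cc(C)c(OCOC)c(C=O)c1 | intermediate
4 | [5-methoxy-2-(methoxymethoxy)-3-methylphenyl]methanol | COc1cc(C)c(OCOC)c(CO)c1 | intermediate
5 | 1-(bromomethyl)-5-methoxy-2-(methoxymethoxy)-3-methylbenzene | COc1cc(C)c(OCOC)c(CBr)c1 | intermediate
6 | 3-iodopropan-1-ol | OCCCI | starting material
7 | tert-butyl(3-iodopropoxy)diphenylsilane | CC(C)(C)[Si](OCCCI)(c1ccccc1)c1ccccc1 | intermediate
8 | 4,4-dimethoxycyclohexa-2,5-dien-1-one | COC1(OC)C=CC(=O)C=C1 | starting material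
9 | bis{3-[tert-butyl(diphenyl)silyloxy]propyl}zinc (not isolated) | CC(C)(C)[Si](OCCC[Zn]CCCO[Si](c1ccccc1)(c1ccccc1)C(C)(C)C)(c1ccccc1)c1ccccc1 | intermediate
10 | (5S)-5-[3-(TBDPSO)propyl]-4,4-dimethoxycyclohex-2-en-1-one | O=C1C=CC(OC)(OC)[C@@H](CCCO[Si](c2ccccc2)(c2ccccc2)C(C)(C)C)C1 | intermediate
11 | lithium (3S)-3-[3-(TBDPSO)propyl]-4,4-dimethoxycyclohexa-1,5-dien-1-olate (not isolated) | [Li]OC1=C[C@H](CCCO[Si](c2ccccc2)(c2ccccc2)C(C)(C)C)C(OC)(OC)C=C1 | intermediate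
12 | (5S,6S)-5-[3-(TBDPSO)propyl]-4,4-dimethoxy-6-methylcyclohex-2-en-1-one | O=C1C=CC(OC)(OC)[C@@H](CCCO[Si](c2ccccc2)(c2ccccc2)C(C)(C)C)[C@@H]1C | intermediate
13 | pent-1-en-3-one (ethyl vinyl ketone) | C=CC(=O)CC | starting material
14 | (5S,6S)-5-[3-(TBDPSO)propyl]-4,4-dimethoxy-6-methyl-6-(3-oxopentyl)cyclohex-2-en-1-one | O=C1C=CC(OC)(OC)[C@@H](CCCO[Si](c2ccccc2)(c2ccccc2)C(C)(C)C)[C@]1(C)CCC(=O)CC | intermediate
15 | (2S,3S)-3-[3-(TBDPSO)propyl]-4,4-dimethoxy-2-methyl-2-(3-oxopentyl)cyclohexan-1-one | O=C1CCC(OC)(OC)[C@@H](CCCO[Si](c2ccccc2)(c2ccccc2)C(C)(C)C)[C@]1(C)CCC(=O)CC | intermediate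
16 | (4aS,5S)-5-[3-(TBDPSO)propyl]-6,6-dimethoxy-1,4a-dimethyl-4,4a,5,6,7,8-hexahydronaphthalen-2(3H)-one | CC1=C2CCC(OC)(OC)[C@@H](CCCO[Si](c3ccccc3)(c3ccccc3)C(C)(C)C)[C@]2(C)CCC1=O | intermediate
17 | (4aS,5S)-5-[3-(TBDPSO)propyl]-1,4a-dimethyl-4,4a,7,8-tetrahydronaphthalene-2,6(3H,5H)-dione | CC1=C2CCC(=O)[C@@H](CCCO[Si](c3ccccc3)(c3ccccc3)C(C)(C)C)[C@]2(C)CCC1=O | intermediate
18 | (4aS,5S,6R)-5-[3-(TBDPSO)propyl]-6-hydroxy-1,4a-dimethyl-4,4a,5,6,7,8-hexahydronaphthalen-2(3H)-one | CC1=C2CC[C@@H](O)[C@@H](CCCO[Si](c3ccccc3)(c3ccccc3)C(C)(C)C)[C@]2(C)CCC1=O | intermediate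
19 | (4aS,5S,6R)-5-[3-(TBDPSO)propyl]-1,4a-dimethyl-6-(TESO)-4,4a,5,6,7,8-hexahydronaphthalen-2(3H)-one | CC1=C2CC[C@@H](O[Si](CC)(CC)CC)[C@@H](CCCO[Si](c3ccccc3)(c3ccccc3)C(C)(C)C)[C@]2(C)CCC1=O | intermediate
20 | potassium (4aS,5S,6R)-5-[3-(TBDPSO)propyl]-1,4a-dimethyl-6-(TESO)-3,4,4a,5,6,7-hexahydronaphthalen-2-olate (not isolated) | [K]OC1=C(C)C2=CC[C@@H](O[Si](CC)(CC)CC)[C@@H](CCCO[Si](c3ccccc3)(c3ccccc3)C(C)(C)C)[C@]2(C)CC1 | intermediate
21 | (1R,4aS,5S,6R)-1-(ArCH2)-5-[3-(TBDPSO)propyl]-1,4a-dimethyl-6-(TESO)-3,4,4a,5,6,7-hexahydronaphthalen-2(1H)-one | COc1cc(C)c(OCOC)c(C[C@]2(C)C3=CC[C@@H](O[Si](CC)(CC)CC)[C@@H](CCCO[Si](c4ccccc4)(c4ccccc4)C(C)(C)C)[C@]3(C)CCC2=O)c1 | intermediate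
22 | tert-butyl{3-[(1S,2R,5S,8aS)-5-(ArCH2)-5,8a-dimethyl-6-methylidene-2-(TESO)-1,2,3,5,6,7,8,8a-octahydronaphthalen-1-yl]propoxy}diphenylsilane | COc1cc(C)c(OCOC)c(C[C@]2(C)C3=CC[C@@H](O[Si](CC)(CC)CC)[C@@H](CCCO[Si](c4ccccc4)(c4ccccc4)C(C)(C)C)[C@]3(C)CCC2=C)c1 | intermediate
23 | tert-butyl{3-[(1S,2R,5S,6R,8aS)-5-(ArCH2)-5,6,8a-trimethyl-2-(TESO)-1,2,3,5,6,7,8,8a-octahydronaphthalen-1-yl]propoxy}diphenylsilane | COc1cc(C)c(OCOC)c(C[C@]2(C)C3=CC[C@@H](O[Si](CC)(CC)CC)[C@@H](CCCO[Si](c4ccccc4)(c4ccccc4)C(C)(C)C)[C@]3(C)CC[C@H]2C)c1 | intermediate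
24 | (1S,2R,5S,6R,8aS)-5-(ArCH2)-1-[3-(TBDPSO)propyl]-5,6,8a-trimethyl-1,2,3,5,6,7,8,8a-octahydronaphthalen-2-ol | COc1cc(C)c(OCOC)c(C[C@]2(C)C3=CC[C@@H](O)[C@@H](CCCO[Si](c4ccccc4)(c4ccccc4)C(C)(C)C)[C@]3(C)CC[C@H]2C)c1 | intermediate
25 | (1S,2R,4aS,5S,6R,8aR)-5-(ArCH2)-1-[3-(TBDPSO)propyl]-5,6,8a-trimethyldecahydronaphthalen-2-ol | COc1cc(C)c(OCOC)c(C[C@]2(C)[C@@H]3CC[C@@H](O)[C@@H](CCCO[Si](c4ccccc4)(c4ccccc4)C(C)(C)C)[C@]3(C)CC[C@H]2C)c1 | intermediate
26 | (1S,4aS,5S,6R,8aR)-5-(ArCH2)-1-[3-(TBDPSO)propyl]-5,6,8a-trimethyloctahydronaphthalen-2(1H)-one | COc1cc(C)c(OCOC)c(C[C@]2(C)[C@@H]3CCC(=O)[C@@H](CCCO[Si](c4ccccc4)(c4ccccc4)C(C)(C)C)[C@]3(C)CC[C@H]2C)c1 | intermediate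
27 | potassium (1S,4aS,5S,6R,8aR)-5-(ArCH2)-1-[3-(TBDPSO)propyl]-5,6,8a-trimethyl-1,4,4a,5,6,7,8,8a-octahydronaphthalen-2-olate (not isolated) | COc1cc(C)c(OCOC)c(C[C@]2(C)[C@@H]3CC=C(O[K])[C@@H](CCCO[Si](c4ccccc4)(c4ccccc4)C(C)(C)C)[C@]3(C)CC[C@H]2C)c1 | intermediate
28 | (1S,4aS,5S,6R,8aR)-5-(ArCH2)-1-[3-(TBDPSO)propyl]-5,6,8a-trimethyl-1,4,4a,5,6,7,8,8a-octahydronaphthalen-2-yl trifluoromethanesulfonate | COc1cc(C)c(OCOC)c(C[C@]2(C)[C@@H]3CC=C(OS(=O)(=O)C(F)(F)F)[C@@H](CCCO[Si](c4ccccc4)(c4ccccc4)C(C)(C)C)[C@]3(C)CC[C@H]2C)c1 | intermediate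
29 | 4,4,5,5-tetramethyl-2-(prop-1-en-2-yl)-1,3,2-dioxaborolane | CC(=C)B1OC(C)(C)C(C)(C)O1 | starting material
30 | tert-butyl{3-[(1S,4aS,5S,6R,8aR)-5-(ArCH2)-5,6,8a-trimethyl-2-(prop-1-en-2-yl)-1,4,4a,5,6,7,8,8a-octahydronaphthalen-1-yl]propoxy}diphenylsilane | COc1cc(C)c(OCOC)c(C[C@]2(C)[C@@H]3CC=C(C(C)=C)[C@@H](CCCO[Si](c4ccccc4)(c4ccccc4)C(C)(C)C)[C@]3(C)CC[C@H]2C)c1 | intermediate
31 | tert-butyl{3-[(1S,4aS,5S,6R,8aR)-5-(ArCH2)-5,6,8a-trimethyl-2-(propan-2-ylidene)decahydronaphthalen-1-yl]propoxy}diphenylsilane | COc1cc(C)c(OCOC)c(C[C@]2(C)[C@@H]3CCC(=C(C)C)[C@@H](CCCO[Si](c4ccccc4)(c4ccccc4)C(C)(C)C)[C@]3(C)CC[C@H]2C)c1 | intermediate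
32 | 3-[(1S,4aS,5S,6R,8aR)-5-(ArCH2)-5,6,8a-trimethyl-2-(propan-2-ylidene)decahydronaphthalen-1-yl]propan-1-ol | COc1cc(C)c(OCOC)c(C[C@]2(C)[C@@H]3CCC(=C(C)C)[C@@H](CCCO)[C@]3(C)CC[C@H]2C)c1 | intermediate
33 | 3-[(1S,4aS,5S,6R,8aR)-5-(ArCH2)-5,6,8a-trimethyl-2-(propan-2-ylidene)decahydronaphthalen-1-yl]propanal (not isolated) | COc1cc(C)c(OCOC)c(C[C@]2(C)[C@@H]3CCC(=C(C)C)[C@@H](CCC=O)[C@]3(C)CC[C@H]2C)c1 | intermediate
34 | 3-[(1S,4aS,5S,6R,8aR)-5-(ArCH2)-5,6,8a-trimethyl-2-(propan-2-ylidene)decahydronaphthalen-1-yl]propanoic acid | COc1cc(C)c(OCOC)c(C[C@]2(C)[C@@H]3CCC(=C(C)C)[C@@H](CCC(=O)O)[C@]3(C)CC[C@H]2C)c1 | intermediate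
35 | trimethylsilyl 3-[(1S,4aS,5S,6R,8aR)-5-{[5-methoxy-3-methyl-2-(trimethylsilyloxy)phenyl]methyl}-5,6,8a-trimethyl-2-(propan-2-ylidene)decahydronaphthalen-1-yl]propanoate (not isolated) | COc1cc(C)c(O[Si](C)(C)C)c(C[C@]2(C)[C@@H]3CCC(=C(C)C)[C@@H](CCC(=O)O[Si](C)(C)C)[C@]3(C)CC[C@H]2C)c1 | intermediate
36 | 3-[(1S,4aS,5S,6R,8aR)-5-[(2-hydroxy-5-methoxy-3-methylphenyl)methyl]-5,6,8a-trimethyl-2-(propan-2-ylidene)decahydronaphthalen-1-yl]propanoic acid | COc1cc(C)c(O)c(C[C@]2(C)[C@@H]3CCC(=C(C)C)[C@@H](CCC(=O)O)[C@]3(C)CC[C@H]2C)c1 | target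

**Count and risks**

Total step count: 25 (4 for bromide 5, 1 for iodide 7, 20 in the main line).
Longest linear sequence: 21 steps (6 → 7 → 10 → … → 36, steps 5 to 25).

Steps most likely to fail:

Step 18 (directed hydrogenation). The α face of the C4=C4a alkene lies between the C5 and C8a methyl groups, so the iridium catalyst may fail to bind there or may give the trans-fused isomer. The fallback delivers the ring-fusion hydrogen intramolecularly and sets out from 23. Allylic oxidation at C3 (CrO3, 3,5-dimethylpyrazole, CH2Cl2, −20 °C) gives the conjugated enone F1. Condensation with TsNHNH2 (EtOH, 60 °C) gives the tosylhydrazone F2. Catecholborane (CHCl3, 0 °C), then NaOAc·3H2O at reflux, brings about reductive alkene transposition: hydride adds to C=N anti to the neighbouring silyloxy group, and the resulting allylic diazene passes its hydrogen suprafacially to C4a, giving the cis-fused alkene silyl ether F3. HF·pyridine then gives the allylic alcohol F4, and hydrogenation of its disubstituted alkene (H2, RhCl(PPh3)3) comes back to the route at 25.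

Step 22 (1,4-hydrogenation). The diene carries a substituted neighbour at C1 and may bind the chromium catalyst poorly, or the arene of the substrate may sequester the metal. The fallback builds the alkene from the ketone instead and sets out from 26. Dibromo-olefination (PPh3, CBr4, PhMe, 80 °C) gives the gem-dibromoalkene F5, and a double Negishi methylation (Me2Zn, Pd(P(t-Bu)3)2, THF, 50 °C) comes back to the route at 31, bypassing 28 and 30.

Step 12 (ketoreductase). No enzyme of the panel may accept this lipophilic bicyclic ketone with the required facial preference. The fallback replaces catalyst control by substrate control and sets out from 17. LiBH(s-Bu)3 in THF at −78 °C attacks the ring-A ketone equatorially, because the axial path is blocked by the syn-axial angular methyl, and the hindered enone is left alone. This gives the same axial alcohol and comes back to the route at 18 directly; no compound outside the list is made (F0).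

**Further compounds**

F1 | step 18 | (3S,4S,4aS,7R,8S)-8-(ArCH2)-4-[3-(TBDPSO)propyl]-4a,7,8-trimethyl-3-(TESO)-4,4a,5,6,7,8-hexahydronaphthalen-2(3H)-one | COc1cc(C)c(OCOC)c(C[C@]2(C)C3=CC(=O)[C@@H](O[Si](CC)(CC)CC)[C@@H](CCCO[Si](c4ccccc4)(c4ccccc4)C(C)(C)C)[C@]3(C)CC[C@H]2C)c1
F2 | step 18 | N′-[(3S,4S,4aS,7R,8S)-8-(ArCH2)-4-[3-(TBDPSO)propyl]-4a,7,8-trimethyl-3-(TESO)-4,4a,5,6,7,8-hexahydronaphthalen-2(3H)-ylidene]-4-methylbenzenesulfonohydrazide | COc1cc(C)c(OCOC)c(C[C@]2(C)C3=CC(=NNS(=O)(=O)c4ccc(C)cc4)[C@@H](O[Si](CC)(CC)CC)[C@@H](CCCO[Si](c4ccccc4)(c4ccccc4)C(C)(C)C)[C@]3(C)CC[C@H]2C)c1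
F3 | step 18 | tert-butyl{3-[(1S,2R,4aS,5S,6R,8aR)-5-(ArCH2)-5,6,8a-trimethyl-2-(TESO)-1,2,4a,5,6,7,8,8a-octahydronaphthalen-1-yl]propoxy}diphenylsilane | COc1cc(C)c(OCOC)c(C[C@]2(C)[C@@H]3C=C[C@@H](O[Si](CC)(CC)CC)[C@@H](CCCO[Si](c4ccccc4)(c4ccccc4)C(C)(C)C)[C@]3(C)CC[C@H]2C)c1
F4 | step 18 | (1S,2R,4aS,5S,6R,8aR)-5-(ArCH2)-1-[3-(TBDPSO)propyl]-5,6,8a-trimethyl-1,2,4a,5,6,7,8,8a-octahydronaphthalen-2-ol | COc1cc(C)c(OCOC)c(C[C@]2(C)[C@@H]3C=C[C@@H](O)[C@@H](CCCO[Si](c4ccccc4)(c4ccccc4)C(C)(C)C)[C@]3(C)CC[C@H]2C)c1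
F5 | step 22 | tert-butyl{3-[(1S,4aS,5S,6R,8aR)-2-(dibromomethylidene)-5-(ArCH2)-5,6,8a-trimethyldecahydronaphthalen-1-yl]propoxy}diphenylsilane | COc1cc(C)c(OCOC)c(C[C@]2(C)[C@@H]3CCC(=C(Br)Br)[C@@H](CCCO[Si](c4ccccc4)(c4ccccc4)C(C)(C)C)[C@]3(C)CC[C@H]2C)c1
F0 | step 12 | none | none
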